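**Strategy**

The cycloheptane ring (C6, C7, C8, C9, C10, C1, C5) carries cis oxygens on C5 and C9, an oxygen on C6 and carbonyl-derived carbons at C7 and C1, which is the imprint of an 8-oxabicyclo[3.2.1]octan-3-one. The route therefore rests on a (4+3) cycloaddition between 3-methoxyfuran (C5, C1, C10, C9 and the bridging oxygen) and a chiral alkoxy-substituted 2-siloxyallyl cation (C6, C7, C8), which forms C5–C6 and C8–C9, closes the carbocycle and sets C5, C6 and C9 in one operation. The precursor is a mixed methyl (S)-1-phenylethyl acetal of 2-(triethylsilyloxy)acrolein. The bridge is later opened, the C9 oxygen returned, and the lactone and enone are added last.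

Key step: step 4

Numbering: C6 = lactone O–CH, C7 = ring-fusion CH, C8 = CH2, C9 = CHOH, C10 = CHMe (methyl C14), C1 = C(OH) bearing C2(=O)–C3=C4–C15, C5 = CH–O-ester; C11, C12, C13 = lactone α-carbon, carbonyl and exocyclic methylene.

Assumption: the sense of induction of the (S)-1-phenylethyl group is taken to be as drawn for step 4; should it prove opposite, (R)-1-phenylethanol is used and nothing else changes.

**Route**

Step 1
Reactants: 1 1,1-dimethoxypropan-2-one; 2 (S)-1-phenylethanol
Product: 3 1-methoxy-1-[(S)-1-phenylethoxy]propan-2-one (both epimers at the acetal carbon)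
Conditions: PPTS (cat.), cyclohexane, reflux, 4 Å sieves (MeOH removed)
Reagents that add atoms: none
Why: Acid-catalysed transacetalisation driven by removal of methanol swaps one methoxy group for the chiral alkoxy group; the acetal carbon forms as both epimers, which is harmless because it becomes planar in step 4.

Step 2
Reactants: 3 1-methoxy-1-[(S)-1-phenylethoxy]propan-2-one
Product: 4 1-methoxy-1-[(S)-1-phenylethoxy]-2-(triethylsilyloxy)prop-2-ene
Conditions: LiN(iPr)2, THF, −78 °C; Et3SiCl, −78 °C → rt
Reagents that add atoms: chlorotriethylsilane, CC[Si](Cl)(CC)CC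
Why: Kinetic deprotonation of the methyl group and O-silylation (silyl enol ether formation) under basic conditions give the siloxyallyl acetal without exposing the acid-labile mixed acetal to a silyl triflate.

Step 3
Reactants: 5 3-bromofuran
Product: 6 3-methoxyfuran
Conditions: NaOMe, CuBr (10 mol %), MeOH/NMP, 100 °C
Reagents that add atoms: sodium methoxide, C[O-].[Na+]
Why: Ullmann-type copper-catalysed C–O coupling exchanges bromide for methoxide on the heteroaryl bromide.

Step 4
Reactants: 4 1-methoxy-1-[(S)-1-phenylethoxy]-2-(triethylsilyloxy)prop-2-ene; 6 3-methoxyfuran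
Product: 9 7-methoxy-2-[(S)-1-phenylethoxy]-8-oxabicyclo[3.2.1]oct-6-en-3-one (C6 alkoxy equatorial; C1=C10 methyl enol ether; C7 ketone), via siloxyallyl cation triflate 7 (not isolated), via furanium triflate 8 (not isolated)
Conditions: Me3SiOTf (0.1 equiv), 6 (3 equiv), CH2Cl2, −95 °C; Et3N quench
Reagents that add atoms: none
Why: Me3SiOTf ionises the mixed acetal by removing its methoxy group to give the E-configured alkoxy-2-siloxyallyl cation 7; C2 of 3-methoxyfuran, activated by both oxygens, adds to the oxocarbenium carbon (bond C5–C6), and the enol silane carbon C8 then adds to the methoxy-stabilised furanium ion 8 at C9 with release of Et3SiOTf, which carries the chain. The closest known reaction type is the silyl triflate-promoted (4+3) cycloaddition of furan with alkoxy-substituted 2-siloxyallyl cations made from mixed acetals of 2-siloxyacrolein; only the 3-methoxy substituent on the diene is new. The C8–C9 bond closes the seven-membered carbocycle (C1, C5, C6, C7, C8, C9, C10) by a 7-(enolendo)-exo-trig addition of the enol silane to the C9 oxocarbenium carbon and at the same time the six-membered oxacycle (O, C5, C6, C7, C8, C9) of the oxabicycle. C6 is controlled by the auxiliary; C5 and C9 are controlled by the compact approach that leaves the C6 alkoxy group equatorial (trans to the bridge), the bridge itself being necessarily cis. The step needs regioselectivity (methoxy-bearing C1 next to C5), facial selectivity and the equatorial alkoxy group; these should be secured by the polarity match between the most nucleophilic furan carbon and the oxocarbenium carbon, by the auxiliary, and by working at −95 °C, which also disfavours proton loss from 8 back to an aromatic furan.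

Step 5
Reactants: 9 (4+3) adduct
Product: 10 C7 axial alcohol of the adduct (hydroxyl cis to the C6 ether)
Conditions: LiBH(s-Bu)3, THF, −78 °C; H2O
Reagents that add atoms: none
Why: Diastereoselective ketone reduction in which the bulky borohydride attacks C7 along the equatorial trajectory on the convex side, giving the axial alcohol; this centre is temporary and is reoxidised in step 12.

Step 6
Reactants: 10 C7 axial alcohol
Product: 11 C7 tert-butyldimethylsilyl ether
Conditions: t-BuMe2SiCl, imidazole, DMAP (cat.), DMF, 40 °C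
Reagents that add atoms: tert-butyldimethylsilyl chloride, CC(C)(C)[Si](C)(C)Cl
Why: Standard silylation parks C7 so that C1 will be the only carbonyl during the next steps; the basic medium leaves the enol ether intact.

Step 7
Reactants: 11 C7 silyl ether with C1=C10 methyl enol ether
Product: 13 C1 ketone with exo (dimethylamino)methyl group at C10, via methoxycarbenium iodide 12 (not isolated)
Conditions: (CH2=NMe2)I, CH2Cl2, 0 °C → rt
Reagents that add atoms: dimethylmethyleneiminium iodide, C=[N+](C)C.[I-]
Why: Mannich reaction in which the nucleophilic C10 of the enol ether attacks the iminium ion from the exo face (the side of the oxygen bridge) and iodide O-demethylates the methoxycarbenium ion 12 to the C1 ketone; the new carbon becomes C14.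

Step 8
Reactants: 13 C10 Mannich base
Product: 15 C10 exo-methylene C1 ketone, via ammonium iodide 14 (not isolated)
Conditions: MeI, THF, rt; then NaHCO3 (aq), CH2Cl2, rt
Reagents that add atoms: none
Why: Exhaustive N-methylation followed by E1cB (Hofmann-type) elimination of trimethylamine from the β-ammonium ketone gives the exocyclic enone and erases the provisional C10 centre.

Step 9
Reactants: 15 C10 exo-methylene C1 ketone
Product: 16 C1 ketone with endo methyl at C10
Conditions: H2 (1 atm), RhCl(PPh3)3 (5 mol %), benzene, rt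
Reagents that add atoms: none
Why: Homogeneous hydrogenation reduces only the 1,1-disubstituted enone alkene, sparing the benzylic ether and the allylic C9–O bond that Pd/C would endanger, and delivers hydrogen from the open exo face so that the C10 methyl ends endo (C10 set).

Step 10
Reactants: 16 C1 ketone with endo C10 methyl
Product: 17 C1 tertiary alcohol (endo hydroxyl) bearing an exo 1-ethoxyvinyl group
Conditions: ethyl vinyl ether, t-BuLi, THF, −78 → 0 °C; CeCl3, −78 °C; then 16, −78 °C; NH4Cl (aq)
Reagents that add atoms: ethyl vinyl ether, C=COCC (delivered as 1-ethoxyvinyllithium, [Li]C(=C)OCC)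
Why: 1,2-Addition of the weakly basic organocerium acyl-anion equivalent to the C1 ketone from the exo face gives the endo hydroxyl (C1 set, trans to O5) without epimerising the kinetically installed C10 methyl.

Step 11
Reactants: 17 C1 tertiary alcohol with C7 silyl ether
Product: 18 C7,C1 diol
Conditions: Bu4NF, THF, 0 °C → rt
Reagents that add atoms: none
Why: Fluoride-mediated desilylation frees the C7 alcohol under basic conditions in which the enol ether, benzylic ether and tertiary alcohol are inert.

Step 12
Reactants: 18 C7,C1 diol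
Product: 19 C7 ketone with free C1 hydroxyl
Conditions: Dess–Martin periodinane, pyridine, CH2Cl2, 0 °C → rt
Reagents that add atoms: none
Why: Dess–Martin oxidation converts the secondary C7 alcohol to the ketone, the tertiary alcohol cannot be oxidised and the pyridine buffer protects the enol ether from acetic acid.

Step 13
Reactants: 19 C7 ketone with free C1 hydroxyl
Product: 20 C7 ketone with C1 trimethylsilyl ether
Conditions: N-(trimethylsilyl)imidazole, CH2Cl2, rt
Reagents that add atoms: N-(trimethylsilyl)imidazole, C[Si](C)(C)n1ccnc1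
Why: Silylation of the hindered tertiary alcohol with a neutral silyl-transfer reagent avoids enolising the C7 ketone, which a silyl triflate and amine would do with premature bridge opening.

Step 14
Reactants: 21 (S)-2-methylbutanoic acid
Product: 22 (S)-2-methylbutanoyl chloride
Conditions: (COCl)2, DMF (cat.), CH2Cl2, 0 °C → rt; volatiles removed
Reagents that add atoms: oxalyl chloride, ClC(=O)C(Cl)=O
Why: Acid chloride formation through the chloroiminium (Vilsmeier-type) intermediate without added base, so the α-stereocentre is not epimerised.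

Step 15
Reactants: 20 C7 ketone with C1 trimethylsilyl ether; 22 (S)-2-methylbutanoyl chloride
Product: 24 cyclohept-2-enone (C7 ketone, C8=C9) carrying the C5 (S)-2-methylbutanoate, via lithium alkoxide 23 (not isolated)
Conditions: LiN(iPr)2 (1.05 equiv), THF, −78 → −20 °C; then 22 (1.5 equiv), −78 → 0 °C
Reagents that add atoms: none
Why: Kinetic deprotonation at the unhindered C8 methylene gives the C7–C8 enolate, which on warming expels the bridging oxygen from C9 (E1cB β-elimination, the known base-induced opening of 8-oxabicyclo[3.2.1]octan-3-ones) to give alkoxide 23, and immediate O-acylation fixes the ester on O5 before retro-aldol cleavage can intervene.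

Step 16
Reactants: 24 cyclohept-2-enone with C5 ester
Product: 26 C9 β-hydroxy ketone (hydroxyl cis to O5 and trans to the C10 methyl), via pinacol boronate 25 (not isolated)
Conditions: B2pin2, CuCl (5 mol %), NaOtBu (10 mol %), bis[2-(diphenylphosphino)phenyl] ether (5 mol %), MeOH (2 equiv), THF, rt; then NaBO3·4H2O, THF/H2O, rt
Reagents that add atoms: bis(pinacolato)diboron, CC1(C)OB(OC1(C)C)B1OC(C)(C)C(C)(C)O1 (boron present only in 25); sodium perborate, [Na+].[O-]OB=O (the C9 oxygen)
Why: Copper-catalysed conjugate borylation adds boron to C9 anti to the adjacent C10 methyl group and perborate oxidation replaces boron by hydroxyl with retention, which returns the C9 oxygen on the face of O5 (C9 set).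

Step 17
Reactants: 26 C9 β-hydroxy ketone
Product: 27 C9 tert-butyldimethylsilyl ether
Conditions: t-BuMe2SiOTf, 2,6-lutidine, CH2Cl2, −78 °C
Reagents that add atoms: tert-butyldimethylsilyl trifluoromethanesulfonate, CC(C)(C)[Si](C)(C)OS(=O)(=O)C(F)(F)F
Why: Low-temperature silylation with a hindered base protects O9 with a group that outlasts the coming acid step and prevents retro-aldol or dehydration of the β-hydroxy ketone later.

Step 18
Reactants: 27 fully protected β-silyloxy ketone
Product: 28 methyl ketone with free C1 hydroxyl (C6 ether and C9 silyl ether retained)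
Conditions: 1 M HCl (aq)/THF, 0 °C → rt
Reagents that add atoms: water, O
Why: Acid-catalysed enol ether hydrolysis through the ethoxycarbenium ion unmasks the C2 methyl ketone and the same acid removes the tertiary trimethylsilyl ether, while the secondary tert-butyldimethylsilyl ether survives.

Step 19
Reactants: 28 methyl ketone with C6 1-phenylethyl ether
Product: 29 C6 alcohol (α-hydroxy ketone)
Conditions: H2 (1 atm), Pd/C (10%), EtOAc, rt
Reagents that add atoms: none
Why: Hydrogenolysis of the benzylic C–O bond removes the auxiliary as ethylbenzene at the one stage where the molecule has no alkene, and the silyl ether, ester and ketones are inert in ethyl acetate.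

Step 20
Reactants: 29 C6 alcohol
Product: 30 C6 diethylphosphonoacetate
Conditions: (EtO)2P(O)CH2CO2H, DCC, DMAP (cat.), CH2Cl2, 0 °C → rt
Reagents that add atoms: diethylphosphonoacetic acid, CCOP(=O)(CC(=O)O)OCC
Why: Steglich esterification acylates the secondary C6 hydroxyl (bringing C11 and C12), the tertiary C1 hydroxyl being too hindered to compete.

Step 21
Reactants: 30 C6 diethylphosphonoacetate
Product: 31 fused butenolide (C7=C11)
Conditions: LiCl, iPr2NEt, MeCN, rt
Reagents that add atoms: none
Why: Intramolecular Horner–Wadsworth–Emmons reaction under Masamune–Roush conditions closes the five-membered lactone onto the C7 ketone, the mild amine base deprotonating only the phosphonate and sparing the β-silyloxy ketone and the C6 centre.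

Step 22
Reactants: 31 fused butenolide
Product: 33 cis-fused lactone with (dimethylamino)methyl group at C11, via silyl ketene acetal 32 (not isolated)
Conditions: [(Ph3P)CuH]6 (0.25 equiv), Me3SiCl, toluene/THF, −40 °C → rt; then (CH2=NMe2)I, CH2Cl2, rt; NaHCO3 (aq)
Reagents that add atoms: dimethylmethyleneiminium iodide, C=[N+](C)C.[I-] (chlorotrimethylsilane, C[Si](C)(C)Cl, leaves silicon only in 32)
Why: Chemoselective copper hydride 1,4-reduction of the butenolide (the isolated ketone is not reduced) delivers hydride to C7 on the convex face bearing H6, giving the cis ring fusion (C7 set), and the enolate trapped as ketene acetal 32 undergoes a Mukaiyama–Mannich reaction at C11 that brings in C13.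

Step 23
Reactants: 33 C11 Mannich base
Product: 35 cis-fused α-methylene lactone with methyl ketone side chain, via ammonium iodide 34 (not isolated)
Conditions: MeI, THF, rt; then NaHCO3 (aq), CH2Cl2, rt
Reagents that add atoms: none
Why: N-Methylation and mild-base E1cB elimination of trimethylamine generate the exocyclic methylene and erase the provisional C11 centre without touching C7.

Step 24
Reactants: 35 α-methylene lactone with methyl ketone
Product: 37 β-hydroxy ketone aldol adduct (both epimers at C4), via boron enolate 36 (not isolated)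
Conditions: n-Bu2BOTf (2.2 equiv), iPr2NEt (2.5 equiv), CH2Cl2, −78 °C; MeCHO, −78 → −20 °C; pH 7 buffer/MeOH (no peroxide)
Reagents that add atoms: acetaldehyde, CC=O (dibutylboron triflate, CCCCB(CCCC)OS(=O)(=O)C(F)(F)F, leaves boron only in 36)
Why: Boron-mediated aldol reaction in which soft enolisation occurs only at the methyl ketone (the tertiary hydroxyl being tied up as a borinate) and addition to acetaldehyde brings C4 and C15; the carbinol configuration is irrelevant because it is removed next.

Step 25
Reactants: 37 aldol adduct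
Product: 39 (E)-enone with C9 silyl ether, via mesylate 38 (not isolated)
Conditions: MsCl, Et3N, CH2Cl2, 0 °C → rt
Reagents that add atoms: none
Why: Mesylation of the secondary aldol hydroxyl and in situ E1cB elimination give the conjugated enone in the thermodynamically favoured (E) geometry, the hindered tertiary hydroxyl staying free.

Step 26
Reactants: 39 (E)-enone with C9 silyl ether
Product: 40 target CNP0331957.1
Conditions: HF·pyridine, THF, 0 °C → rt
Reagents that add atoms: none
Why: Fluoride cleavage of the secondary silyl ether under mildly acidic conditions, which the α-methylene lactone, enone and esters tolerate, releases the target.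

**Compound list**

1 | 1,1-dimethoxypropan-2-one | CC(=O)C(OC)OC | starting material
2 | (S)-1-phenylethanol | C[C@H](O)c1ccccc1 | starting material
3 | 1-methoxy-1-[(S)-1-phenylethoxy]propan-2-one, epimers at the acetal carbon | CC(=O)C(OC)O[C@@H](C)c1ccccc1 | intermediate
4 | 1-methoxy-1-[(S)-1-phenylethoxy]-2-(triethylsilyloxy)prop-2-ene, epimers at the acetal carbon | C=C(O[Si](CC)(CC)CC)C(OC)O[C@@H](C)c1ccccc1 | intermediate
5 | 3-bromofuran | Brc1ccoc1 | starting material
6 | 3-methoxyfuran | COc1ccoc1 | intermediate
7 | E-configured alkoxy-2-siloxyallyl cation triflate (not isolated) | C=C(O[Si](CC)(CC)CC)/C=[O+]/[C@@H](C)c1ccccc1.[O-]S(=O)(=O)C(F)(F)F | intermediate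
8 | 3-methoxy-2H-furanium triflate with the C5–C6 bond formed (not isolated) | C[C@@H](c1ccccc1)O[C@H](C(=C)O[Si](CC)(CC)CC)[C@@H]1[O+]=CC=C1OC.[O-]S(=O)(=O)C(F)(F)F | intermediate
9 | 7-methoxy-2-[(S)-1-phenylethoxy]-8-oxabicyclo[3.2.1]oct-6-en-3-one, C6 alkoxy equatorial | C[C@@H](c1ccccc1)O[C@@H]1C(=O)C[C@@H]2C=C(OC)[C@H]1O2 | intermediate
10 | C7 axial alcohol of 9 | C[C@@H](c1ccccc1)O[C@@H]1[C@H](O)C[C@@H]2C=C(OC)[C@H]1O2 | intermediate
11 | C7 tert-butyldimethylsilyl ether of 10 | C[C@@H](c1ccccc1)O[C@@H]1[C@H](O[Si](C)(C)C(C)(C)C)C[C@@H]2C=C(OC)[C@H]1O2 | intermediate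
12 | C1 methoxycarbenium iodide with exo CH2NMe2 at C10 (not isolated) | C[C@@H](c1ccccc1)O[C@@H]1[C@H](O[Si](C)(C)C(C)(C)C)C[C@@H]2[C@@H](CN(C)C)C(=[O+]C)[C@H]1O2.[I-] | intermediate
13 | C1 ketone with exo (dimethylamino)methyl group at C10 | C[C@@H](c1ccccc1)O[C@@H]1[C@H](O[Si](C)(C)C(C)(C)C)C[C@@H]2[C@@H](CN(C)C)C(=O)[C@H]1O2 | intermediate
14 | trimethylammonium iodide of 13 (not isolated) | C[C@@H](c1ccccc1)O[C@@H]1[C@H](O[Si](C)(C)C(C)(C)C)C[C@@H]2[C@@H](C[N+](C)(C)C)C(=O)[C@H]1O2.[I-] | intermediate
15 | C10 exo-methylene C1 ketone | C[C@@H](c1ccccc1)O[C@@H]1[C@H](O[Si](C)(C)C(C)(C)C)C[C@@H]2C(=C)C(=O)[C@H]1O2 | intermediate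
16 | bicyclic C1 ketone with endo C10 methyl and C7 silyl ether | C[C@@H](c1ccccc1)O[C@@H]1[C@H](O[Si](C)(C)C(C)(C)C)C[C@@H]2[C@H](C)C(=O)[C@H]1O2 | intermediate
17 | C1 tertiary alcohol (endo hydroxyl) with exo 1-ethoxyvinyl group | C[C@@H](c1ccccc1)O[C@@H]1[C@H](O[Si](C)(C)C(C)(C)C)C[C@@H]2[C@H](C)[C@@](O)(C(OCC)=C)[C@H]1O2 | intermediate
18 | C7,C1 diol | C[C@@H](c1ccccc1)O[C@@H]1[C@H](O)C[C@@H]2[C@H](C)[C@@](O)(C(OCC)=C)[C@H]1O2 | intermediate
19 | bicyclic C7 ketone with free C1 hydroxyl | C[C@@H](c1ccccc1)O[C@@H]1C(=O)C[C@@H]2[C@H](C)[C@@](O)(C(OCC)=C)[C@H]1O2 | intermediate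
20 | bicyclic C7 ketone with C1 trimethylsilyl ether | C[C@@H](c1ccccc1)O[C@@H]1C(=O)C[C@@H]2[C@H](C)[C@@](O[Si](C)(C)C)(C(OCC)=C)[C@H]1O2 | intermediate
21 | (S)-2-methylbutanoic acid | CC[C@H](C)C(=O)O | starting material
22 | (S)-2-methylbutanoyl chloride | CC[C@H](C)C(Cl)=O | intermediate
23 | lithium C5 alkoxide of the ring-opened cyclohept-2-enone (not isolated) | C[C@@H](c1ccccc1)O[C@@H]1C(=O)C=C[C@H](C)[C@@](O[Si](C)(C)C)(C(OCC)=C)[C@H]1[O-].[Li+] | intermediate
24 | cyclohept-2-enone (C7 ketone, C8=C9) with C5 (S)-2-methylbutanoate | C[C@@H](c1ccccc1)O[C@@H]1C(=O)C=C[C@H](C)[C@@](O[Si](C)(C)C)(C(OCC)=C)[C@H]1OC(=O)[C@@H](C)CC | intermediate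
25 | C9 pinacol boronate (not isolated) | C[C@@H](c1ccccc1)O[C@@H]1C(=O)C[C@@H](B2OC(C)(C)C(C)(C)O2)[C@H](C)[C@@](O[Si](C)(C)C)(C(OCC)=C)[C@H]1OC(=O)[C@@H](C)CC | intermediate
26 | C9 β-hydroxy ketone | C[C@@H](c1ccccc1)O[C@@H]1C(=O)C[C@@H](O)[C@H](C)[C@@](O[Si](C)(C)C)(C(OCC)=C)[C@H]1OC(=O)[C@@H](C)CC | intermediate
27 | C9 tert-butyldimethylsilyl ether | C[C@@H](c1ccccc1)O[C@@H]1C(=O)C[C@@H](O[Si](C)(C)C(C)(C)C)[C@H](C)[C@@](O[Si](C)(C)C)(C(OCC)=C)[C@H]1OC(=O)[C@@H](C)CC | intermediate
28 | methyl ketone with free C1 hydroxyl and C6 1-phenylethyl ether | C[C@@H](c1ccccc1)O[C@@H]1C(=O)C[C@@H](O[Si](C)(C)C(C)(C)C)[C@H](C)[C@@](O)(C(C)=O)[C@H]1OC(=O)[C@@H](C)CC | intermediate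
29 | C6 alcohol (α-hydroxy ketone) | O[C@@H]1C(=O)C[C@@H](O[Si](C)(C)C(C)(C)C)[C@H](C)[C@@](O)(C(C)=O)[C@H]1OC(=O)[C@@H](C)CC | intermediate
30 | C6 diethylphosphonoacetate | CCOP(=O)(OCC)CC(=O)O[C@@H]1C(=O)C[C@@H](O[Si](C)(C)C(C)(C)C)[C@H](C)[C@@](O)(C(C)=O)[C@H]1OC(=O)[C@@H](C)CC | intermediate
31 | fused butenolide (C7=C11) with methyl ketone side chain | O=C1O[C@@H]2C(=C1)C[C@@H](O[Si](C)(C)C(C)(C)C)[C@H](C)[C@@](O)(C(C)=O)[C@H]2OC(=O)[C@@H](C)CC | intermediate
32 | trimethylsilyl ketene acetal of the cis-fused lactone (not isolated) | C1=C(O[Si](C)(C)C)O[C@@H]2[C@H]1C[C@@H](O[Si](C)(C)C(C)(C)C)[C@H](C)[C@@](O)(C(C)=O)[C@H]2OC(=O)[C@@H](C)CC | intermediate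
33 | cis-fused lactone with (dimethylamino)methyl group at C11 (C11 drawn as expected from convex-face attack; erased in step 23) | CN(C)C[C@@H]1C(=O)O[C@@H]2[C@H]1C[C@@H](O[Si](C)(C)C(C)(C)C)[C@H](C)[C@@](O)(C(C)=O)[C@H]2OC(=O)[C@@H](C)CC | intermediate
34 | trimethylammonium iodide of 33 (not isolated) | C[N+](C)(C)C[C@@H]1C(=O)O[C@@H]2[C@H]1C[C@@H](O[Si](C)(C)C(C)(C)C)[C@H](C)[C@@](O)(C(C)=O)[C@H]2OC(=O)[C@@H](C)CC.[I-] | intermediate
35 | cis-fused α-methylene lactone with methyl ketone side chain | C=C1C(=O)O[C@@H]2[C@H]1C[C@@H](O[Si](C)(C)C(C)(C)C)[C@H](C)[C@@](O)(C(C)=O)[C@H]2OC(=O)[C@@H](C)CC | intermediate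
36 | dibutylboron enolate of the methyl ketone with C1 borinate (not isolated) | C=C1C(=O)O[C@@H]2[C@H]1C[C@@H](O[Si](C)(C)C(C)(C)C)[C@H](C)[C@@](OB(CCCC)CCCC)(C(=C)OB(CCCC)CCCC)[C@H]2OC(=O)[C@@H](C)CC | intermediate
37 | β-hydroxy ketone aldol adduct, both epimers at C4 | C=C1C(=O)O[C@@H]2[C@H]1C[C@@H](O[Si](C)(C)C(C)(C)C)[C@H](C)[C@@](O)(C(=O)CC(C)O)[C@H]2OC(=O)[C@@H](C)CC | intermediate
38 | C4 mesylate of 37 (not isolated) | C=C1C(=O)O[C@@H]2[C@H]1C[C@@H](O[Si](C)(C)C(C)(C)C)[C@H](C)[C@@](O)(C(=O)CC(C)OS(C)(=O)=O)[C@H]2OC(=O)[C@@H](C)CC | intermediate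
39 | (E)-enone with C9 tert-butyldimethylsilyl ether | C=C1C(=O)O[C@@H]2[C@H]1C[C@@H](O[Si](C)(C)C(C)(C)C)[C@H](C)[C@@](O)(C(=O)/C=C/C)[C@H]2OC(=O)[C@@H](C)CC | intermediate
40 | CNP0331957.1 | C=C1C(=O)O[C@@H]2[C@H]1C[C@@H](O)[C@H](C)[C@@](O)(C(=O)/C=C/C)[C@H]2OC(=O)[C@@H](C)CC | target

**Step count**

Total step count: 26. Longest linear sequence: 24 steps (steps 1, 2, 4–13, 15–26); steps 3 and 14 are side branches.

**Steps most likely to fail**

1. Step 4. The furanium intermediate may lose a proton and rearomatise (alkylation of the furan instead of ring closure), the very electron-rich furan may oligomerise under the silyl triflate, or facial and regiochemical control may be insufficient. Fallback, setting out from 4 and returning at 13: the same cation is intercepted with unsubstituted furan, the established diene for this cation class, to give 2-[(S)-1-phenylethoxy]-8-oxabicyclo[3.2.1]oct-6-en-3-one F1. LiBH(s-Bu)3 reduction gives the axial C7 alcohol F2, and silylation gives its tert-butyldimethylsilyl ether F3. Reagent-controlled exo-face hydroboration with the matched enantiomer of diisopinocampheylborane and NaBO3 oxidation should place the hydroxyl on C1, giving the exo C1 alcohol F4, and Dess–Martin oxidation gives the C1 ketone F5. Its only possible enolate (toward C10, LiN(SiMe3)2, THF, −78 °C) is trapped with dimethylmethyleneiminium iodide to give 13.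

2. Step 15. Deprotonation may occur at C6 instead of C8 (which would expel the oxygen from C5), β-elimination from the rigid bicyclic enolate may be slow, or the C5 alkoxide may undergo retro-aldol cleavage before it is acylated. Fallback, setting out from 20 and returning at 24: Me3SiOTf/Et3N (CH2Cl2, 0 °C) forms the enol silane toward C8 and the silyl triflate assists cleavage of the C9–O bond, so that no free alkoxide is ever present; this gives the ring-opened cycloheptenone bis(trimethylsilyl) ether F6. Brief K2CO3 (cat.)/MeOH at 0 °C removes only the secondary silyl group to give the C5 hydroxy cycloheptenone F7, which is acylated with 22 (pyridine, DMAP cat., CH2Cl2, 0 °C) to give 24.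

3. Step 22. The enolate may be protonated (for example by the tertiary hydroxyl) before the Mannich stage, the methyl ketone may be partly reduced, or hydride may be delivered with poor facial selectivity. Fallback, setting out from 31 and returning at 33: heterogeneous hydrogenation (H2, Pd/C, EtOAc) from the convex face gives the cis-fused saturated lactone F8. Soft enolisation with Me3SiOTf/Et3N (CH2Cl2, −78 → 0 °C) masks the methyl ketone as its enol silane and the tertiary alcohol as silyl ether, giving the bis(trimethylsilyl) derivative F9. LiN(iPr)2 (THF, −78 °C) then deprotonates only the lactone α-position, dimethylmethyleneiminium iodide is added at −78 °C, and a citric acid work-up followed by NaHCO3 removes both silyl groups to give 33.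

**Further compounds**

F1 | step 4 | 2-[(S)-1-phenylethoxy]-8-oxabicyclo[3.2.1]oct-6-en-3-one, alkoxy equatorial | C[C@@H](c1ccccc1)O[C@@H]1C(=O)C[C@@H]2C=C[C@H]1O2
F2 | step 4 | axial C7 alcohol of F1 | C[C@@H](c1ccccc1)O[C@@H]1[C@H](O)C[C@@H]2C=C[C@H]1O2
F3 | step 4 | tert-butyldimethylsilyl ether of F2 | C[C@@H](c1ccccc1)O[C@@H]1[C@H](O[Si](C)(C)C(C)(C)C)C[C@@H]2C=C[C@H]1O2
F4 | step 4 | exo C1 alcohol | C[C@@H](c1ccccc1)O[C@@H]1[C@H](O[Si](C)(C)C(C)(C)C)C[C@@H]2C[C@@H](O)[C@H]1O2
F5 | step 4 | C1 ketone without C10 substituent | C[C@@H](c1ccccc1)O[C@@H]1[C@H](O[Si](C)(C)C(C)(C)C)C[C@@H]2CC(=O)[C@H]1O2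
F6 | step 15 | ring-opened cycloheptenone bis(trimethylsilyl) ether (O5 and O1) | C[C@@H](c1ccccc1)O[C@@H]1C(=O)C=C[C@H](C)[C@@](O[Si](C)(C)C)(C(OCC)=C)[C@H]1O[Si](C)(C)C
F7 | step 15 | C5 hydroxy cycloheptenone | C[C@@H](c1ccccc1)O[C@@H]1C(=O)C=C[C@H](C)[C@@](O[Si](C)(C)C)(C(OCC)=C)[C@H]1O
F8 | step 22 | cis-fused saturated lactone | O=C1O[C@@H]2[C@H](C1)C[C@@H](O[Si](C)(C)C(C)(C)C)[C@H](C)[C@@](O)(C(C)=O)[C@H]2OC(=O)[C@@H](C)CC
F9 | step 22 | bis(trimethylsilyl) derivative of F8 (enol silane of the methyl ketone, C1 silyl ether) | O=C1O[C@@H]2[C@H](C1)C[C@@H](O[Si](C)(C)C(C)(C)C)[C@H](C)[C@@](O[Si](C)(C)C)(C(=C)O[Si](C)(C)C)[C@H]2OC(=O)[C@@H](C)CC
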